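**Retrosynthetic overview**
1. The two CHO groups and the free OH groups come last (dibromide → dilithio arene → DMF, then acid); before that the ten-membered ring C closes at C2–C3 by intramolecular alkylation of a C2 sulfone carbanion with a (Z)-allylic chloride.
2. C8–C9 comes from Julia–Kocienski union of chroman aldehyde 20 (fragment A) with sulfone 28 (fragment B), then reduction of the new CH=CH.
3. Fragment B comes from (S)-carvone, which supplies C7 and the cis C4=C5 bond; its ring is opened by α′-hydroxylation and Pb(OAc)4 cleavage.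
4. Chroman ring B: the phenol opens a Sharpless epoxide at C10 with inversion (sets C10); C1 comes from trans alkylation of dihydrocoumarin 8.
5. Key C–C bond (aryl–C7′): catalytic enantioselective Michael (Friedel–Crafts type) addition of phenol 5 to enal 3. Ring order: A (arene, bought) → B (chroman) → C (cyclodecene).

Assumption: the SMILES is taken literally (ring alkene Z; 1S, 7R, 10R, 7′S); labels C1–C15 follow germacrane numbering and C7′ is the benzylic carbon.

**Step 1**
Reactants: 1 3-methylbutanal; 2 (triphenylphosphoranylidene)acetaldehyde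
Product: 3 (E)-5-methylhex-2-enal
Conditions: 1 (1.5 equiv), toluene, 80 °C
Reagents that add atoms: none
Why: Wittig olefination with the stabilised formyl ylide gives the E-enal; no stereocentre.

**Step 2**
Reactants: 4 phloroglucinol
Product: 5 3,5-bis(methoxymethoxy)phenol
Conditions: MOMCl (2.0 equiv), i-Pr2NEt, CH2Cl2/DMF, 0 °C → rt; chromatography
Reagents that add atoms: chloromethyl methyl ether, COCCl
Why: Statistical O-alkylation of two of three equivalent phenols (Williamson-type acetal ether formation); the mono- and tris-ethers are separated.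

**Step 3**
Reactants: 5 3,5-bis(methoxymethoxy)phenol; 3 (E)-5-methylhex-2-enal
Product: 7 (4S)-4-isobutyl-5,7-bis(methoxymethoxy)chroman-2-ol (lactol as anomer mixture), via hydroxy aldehyde 6 (not isolated)
Conditions: (R)-α,α-diphenylprolinol trimethylsilyl ether (20 mol %), PhCO2H (20 mol %), toluene, 0 °C
Reagents that add atoms: none
Why: Iminium-catalysed Michael (Friedel–Crafts type) addition of the phenol ortho carbon to the E-iminium ion, on the face away from the CPh2OSiMe3 group, sets C7′ (S); the adduct closes to the lactol.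

**Step 4**
Reactants: 7 lactol
Product: 8 (4S)-4-isobutyl-5,7-bis(methoxymethoxy)chroman-2-one
Conditions: PhI(OAc)2 (1.2 equiv), TEMPO (0.1 equiv), CH2Cl2, rt
Reagents that add atoms: none
Why: Oxoammonium (TEMPO) oxidation of the lactol to the lactone under nearly neutral conditions that spare the MOM ethers.

**Step 5**
Reactants: 8 lactone
Product: 9 (3S,4S)-4-isobutyl-5,7-bis(methoxymethoxy)-3-[(phenylsulfanyl)methyl]chroman-2-one (3,4-trans)
Conditions: LiN(SiMe3)2, THF, −78 °C; PhSCH2I, DMPU, −78 → −45 °C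
Reagents that add atoms: iodomethyl phenyl sulfide, ICSc1ccccc1
Why: Lactone enolate alkylation occurs anti to the pseudoaxial 4-isobutyl group, setting C1 trans to C7′.

**Step 6**
Reactants: 9 trans-lactone
Product: 10 (3S,4S)-4-isobutyl-5,7-bis(methoxymethoxy)-3-[(phenylsulfanyl)methyl]chroman-2-ol (anomer mixture)
Conditions: i-Bu2AlH (1.1 equiv), CH2Cl2, −78 °C
Reagents that add atoms: none
Why: Partial hydride reduction of the aryl lactone stops at the lactol at low temperature.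

**Step 7**
Reactants: 10 lactol
Product: 11 2-[(4S,5S)-7,7-dibromo-2-methyl-5-[(phenylsulfanyl)methyl]hept-6-en-4-yl]-3,5-bis(methoxymethoxy)phenol
Conditions: CBr4, PPh3, Et3N, CH2Cl2, 0 °C
Reagents that add atoms: carbon tetrabromide, BrC(Br)(Br)Br
Why: Ramirez dibromo-olefination (first half of Corey–Fuchs) traps the open aldehyde form without base strong enough to epimerise C1 or expel thiolate.

**Step 8**
Reactants: 11 dibromoalkene phenol
Product: 12 triisopropylsilyl ether of 11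
Conditions: i-Pr3SiOTf, 2,6-lutidine, CH2Cl2, 0 °C
Reagents that add atoms: triisopropylsilyl trifluoromethanesulfonate, CC(C)[Si](C(C)C)(C(C)C)OS(=O)(=O)C(F)(F)F
Why: Silylation masks the phenol for the organometallic and oxidation steps.

**Step 9**
Reactants: 12 silyl ether
Product: 13 terminal alkyne, ArCH(i-Bu)–CH(CH2SPh)–C≡CH (4S,5S; Ar = 2,4-bis(methoxymethoxy)-6-(triisopropylsilyloxy)phenyl)
Conditions: n-BuLi (2.2 equiv), THF, −78 °C; H2O
Reagents that add atoms: none
Why: Br–Li exchange and Fritsch–Buttenberg–Wiechell rearrangement (second half of Corey–Fuchs) is faster at −78 °C than arene lithiation.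

**Step 10**
Reactants: 13 alkyne
Product: 15 (2E,4S,5S)-5-[2,4-bis(methoxymethoxy)-6-(triisopropylsilyloxy)phenyl]-3,7-dimethyl-4-[(phenylsulfanyl)methyl]oct-2-en-1-ol, via alkenylalane 14 (not isolated)
Conditions: AlMe3 (3 equiv), Cp2ZrCl2 (0.25 equiv), CH2Cl2, 0 °C → rt; n-BuLi, hexane/THF, −78 °C; (CH2O)n, rt
Reagents that add atoms: trimethylaluminium, C[Al](C)C; paraformaldehyde (as formaldehyde), C=O
Why: Negishi zirconium-catalysed syn-carboalumination puts methyl on the internal carbon, and the aluminate adds to formaldehyde with retention, giving only the E-allylic alcohol.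

**Step 11**
Reactants: 15 sulfide allylic alcohol
Product: 16 (2E,4S,5S)-phenylsulfonyl analogue of 15
Conditions: Oxone (2KHSO5·KHSO4·K2SO4), NaHCO3, MeOH/THF/H2O, 0 °C
Reagents that add atoms: potassium peroxymonosulfate, [K+].[O-]S(=O)(=O)OO
Why: Peroxymonosulfate oxidises the sulfide to the sulfone but leaves the alkene alone without a ketone catalyst; the sulfone is needed before the titanium/peroxide step.

**Step 12**
Reactants: 16 allylic alcohol
Product: 17 {(2R,3R)-3-methyl-3-[(2S,3S)-3-aryl-5-methyl-1-(phenylsulfonyl)hexan-2-yl]oxiran-2-yl}methanol (aryl as in 13)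
Conditions: Ti(OiPr)4 (0.2 equiv), D-(−)-diisopropyl tartrate (0.25 equiv), t-BuOOH, 4 Å sieves, CH2Cl2, −20 °C
Reagents that add atoms: tert-butyl hydroperoxide, CC(C)(C)OO
Why: Sharpless asymmetric epoxidation; the D-tartrate gives the (2R,3R)-epoxy alcohol from this E-3-methyl allylic alcohol under reagent control, which fixes the configuration that C10 will take.

**Step 13**
Reactants: 17 epoxy alcohol
Product: 19 (1R)-1-[(2S,3S,4S)-4-isobutyl-5,7-bis(methoxymethoxy)-2-methyl-3-[(phenylsulfonyl)methyl]chroman-2-yl]ethane-1,2-diol, via epoxy phenol 18 (not isolated)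
Conditions: Bu4NF, AcOH, THF, 0 °C; then PPTS (10 mol %), CH2Cl2, rt
Reagents that add atoms: none
Why: After desilylation the phenol opens the epoxide at its tertiary carbon from the rear (acid-promoted 6-exo-tet, inversion), so C10 is set stereospecifically with methyl cis to the C1 side chain.

**Step 14**
Reactants: 19 diol
Product: 20 (2S,3S,4S)-4-isobutyl-5,7-bis(methoxymethoxy)-2-methyl-3-[(phenylsulfonyl)methyl]chroman-2-carbaldehyde
Conditions: NaIO4, THF/pH 7 buffer, 0 °C → rt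
Reagents that add atoms: none
Why: Periodate glycol cleavage gives a non-enolisable aldehyde (C9), so C10 cannot epimerise.

**Step 15**
Reactants: 21 (S)-(+)-carvone
Product: 22 (S)-5-(2-hydroxypropan-2-yl)-2-methylcyclohex-2-en-1-one
Conditions: 50% aq. H2SO4, 0 °C, 24 h
Reagents that add atoms: water, O
Why: Markovnikov acid-catalysed hydration of the isopropenyl group only; the stereocentre (future C7) is untouched.

**Step 16**
Reactants: 22 hydroxy enone
Product: 23 (S)-2-methyl-5-[2-(triethylsilyloxy)propan-2-yl]cyclohex-2-en-1-one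
Conditions: Et3SiOTf, 2,6-lutidine, CH2Cl2, −78 → 0 °C
Reagents that add atoms: triethylsilyl trifluoromethanesulfonate, CC[Si](CC)(CC)OS(=O)(=O)C(F)(F)F
Why: Silylation of the tertiary alcohol prevents retro-aldol and alkoxide side reactions later.

**Step 17**
Reactants: 23 enone
Product: 24 (5S)-6-hydroxy-2-methyl-5-[2-(triethylsilyloxy)propan-2-yl]cyclohex-2-en-1-one (C6 epimers)
Conditions: LiN(i-Pr)2, THF, −78 °C; 2-(phenylsulfonyl)-3-phenyloxaziridine, −78 °C
Reagents that add atoms: 2-(phenylsulfonyl)-3-phenyloxaziridine, O=S(=O)(c1ccccc1)N1OC1c1ccccc1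
Why: Kinetic α′-deprotonation and Davis enolate hydroxylation; the epimer mixture is irrelevant because this carbon becomes the aldehyde.

**Step 18**
Reactants: 24 α′-hydroxy ketone
Product: 25 methyl (2Z,5R)-5-formyl-2,6-dimethyl-6-(triethylsilyloxy)hept-2-enoate
Conditions: Pb(OAc)4, MeOH/PhH (1:1), 0 °C
Reagents that add atoms: methanol, CO
Why: Criegee-type cleavage of the α-ketol in methanol opens the ring to ester (C3) and aldehyde (C8); the ring-derived cis geometry becomes the Z-enoate.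

**Step 19**
Reactants: 25 aldehyde ester
Product: 26 methyl (2Z,5S)-5-(hydroxymethyl)-2,6-dimethyl-6-(triethylsilyloxy)hept-2-enoate
Conditions: NaBH4, MeOH, −40 °C
Reagents that add atoms: none
Why: Chemoselective borohydride reduction of the aldehyde removes the epimerisable centre before it can scramble.

**Step 20**
Reactants: 26 alcohol
Product: 27 methyl (2Z,5R)-2,6-dimethyl-5-{[(1-phenyl-1H-tetrazol-5-yl)sulfanyl]methyl}-6-(triethylsilyloxy)hept-2-enoate
Conditions: 1-phenyl-1H-tetrazole-5-thiol, PPh3, DIAD, THF, 0 °C → rt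
Reagents that add atoms: 1-phenyl-1H-tetrazole-5-thiol, Sc1nnnn1-c1ccccc1
Why: Mitsunobu thioetherification of the primary alcohol; C7 is not involved.

**Step 21**
Reactants: 27 sulfide
Product: 28 methyl (2Z,5R)-2,6-dimethyl-5-{[(1-phenyl-1H-tetrazol-5-yl)sulfonyl]methyl}-6-(triethylsilyloxy)hept-2-enoate
Conditions: (NH4)6Mo7O24·4H2O (0.1 equiv), 30% H2O2, EtOH, 0 °C → rt
Reagents that add atoms: hydrogen peroxide, OO
Why: Molybdate-catalysed sulfide-to-sulfone oxidation; the electron-poor enoate double bond is not epoxidised.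

**Step 22**
Reactants: 28 sulfone (fragment B); 20 aldehyde (fragment A)
Product: 29 coupled alkene: chroman C10 joined through CH=CH (C9=C8, E major) to C7 of the (Z)-enoate chain
Conditions: KN(SiMe3)2, DME, −60 °C → rt (base added to 28, then 20)
Reagents that add atoms: none
Why: Julia–Kocienski olefination of the hindered, non-enolisable aldehyde; the tetrazolyl sulfone is far more acidic than the phenyl sulfone, and alkene geometry does not matter.

**Step 23**
Reactants: 29 alkene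
Product: 30 saturated ester (C8–C9 single bond; Z-enoate intact)
Conditions: 2-nitrobenzenesulfonylhydrazide, Et3N, CH2Cl2, rt (repeated charges)
Reagents that add atoms: none
Why: Diimide reduction prefers the 1,2-disubstituted alkene over the trisubstituted conjugated one and cannot cleave the allylic C–O bond.

**Step 24**
Reactants: 30 ester
Product: 31 (Z)-allylic alcohol (C3 CH2OH)
Conditions: i-Bu2AlH (2.5 equiv), CH2Cl2, −78 °C
Reagents that add atoms: none
Why: 1,2-Reduction of the enoate by the aluminium hydride keeps the Z geometry.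

**Step 25**
Reactants: 31 allylic alcohol
Product: 33 (Z)-allylic chloride, via allylic mesylate 32 (not isolated)
Conditions: MsCl, 2,4,6-collidine, LiCl, DMF, 0 °C
Reagents that add atoms: methanesulfonyl chloride, CS(=O)(=O)Cl (in 32); lithium chloride, [Li+].[Cl-] (in 33)
Why: Collington–Meyers mesylation and SN2 chloride displacement, without allylic transposition or loss of Z geometry.

**Step 26**
Reactants: 33 allylic chloride
Product: 34 ten-membered ring sulfone (C2–C3 bond formed; C2 epimers)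
Conditions: KN(SiMe3)2, THF (0.002 M, slow addition), −78 → 0 °C
Reagents that add atoms: none
Why: Intramolecular SN2 alkylation of the α-sulfonyl carbanion by the allylic chloride at high dilution, with the trans-2,3-disubstituted chroman and the Z-alkene bringing the ends together; the new sulfone-bearing centre is removed next.

**Step 27**
Reactants: 34 cyclic sulfone
Product: 35 macrocycle with C2 as CH2 (bis-MOM ether, triethylsilyl ether)
Conditions: 6% Na(Hg), Na2HPO4, MeOH/THF, −20 °C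
Reagents that add atoms: none
Why: Reductive desulfonylation by electron transfer; the sulfone is not allylic, so the Z-alkene neither migrates nor isomerises.

**Step 28**
Reactants: 35 macrocycle
Product: 36 6,8-dibromochroman
Conditions: NBS (2.1 equiv), NaHCO3, MeCN, −20 → 0 °C
Reagents that add atoms: N-bromosuccinimide, O=C1CCC(=O)N1Br
Why: Electrophilic aromatic bromination of the tri-oxygenated ring at its two free positions is much faster than any reaction of the trisubstituted alkene.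

**Step 29**
Reactants: 36 dibromide
Product: 37 6,8-dicarbaldehyde (bis-MOM ether, triethylsilyl ether)
Conditions: t-BuLi (4.4 equiv), THF, −78 °C; DMF; aq. NH4Cl
Reagents that add atoms: N,N-dimethylformamide, CN(C)C=O
Why: Double Br–Li exchange, with each lithium flanked by chelating oxygens, followed by Bouveault formylation introduces both CHO groups without acid.

**Step 30**
Reactants: 37 protected dialdehyde
Product: 38 target (CNP0570248.1)
Conditions: 2 M aq. HCl, MeOH/THF, rt → 35 °C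
Reagents that add atoms: none
Why: Mild acid cleaves the two MOM acetals (ortho to CHO) and the triethylsilyl ether while the tertiary alcohol, chroman ether and Z-alkene survive; no stereocentre is touched.

**Compound list**
1 | 3-methylbutanal | CC(C)CC=O | starting material
2 | (triphenylphosphoranylidene)acetaldehyde | O=CC=P(c1ccccc1)(c1ccccc1)c1ccccc1 | starting material
3 | (E)-5-methylhex-2-enal | CC(C)C/C=C/C=O | intermediate
4 | phloroglucinol | Oc1cc(O)cc(O)c1 | starting material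
5 | 3,5-bis(methoxymethoxy)phenol | COCOc1cc(O)cc(OCOC)c1 | intermediate
6 | (3S)-3-[2-hydroxy-4,6-bis(methoxymethoxy)phenyl]-5-methylhexanal | O=CC[C@H](CC(C)C)c1c(O)cc(OCOC)cc1OCOC | intermediate (not isolated)
7 | (4S)-4-isobutyl-5,7-bis(methoxymethoxy)chroman-2-ol | OC1C[C@H](CC(C)C)c2c(OCOC)cc(OCOC)cc2O1 | intermediate
8 | (4S)-4-isobutyl-5,7-bis(methoxymethoxy)chroman-2-one | O=C1C[C@H](CC(C)C)c2c(OCOC)cc(OCOC)cc2O1 | intermediate
9 | (3S,4S)-4-isobutyl-5,7-bis(methoxymethoxy)-3-[(phenylsulfanyl)methyl]chroman-2-one | O=C1[C@@H](CSc3ccccc3)[C@H](CC(C)C)c2c(OCOC)cc(OCOC)cc2O1 | intermediate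
10 | (3S,4S)-4-isobutyl-5,7-bis(methoxymethoxy)-3-[(phenylsulfanyl)methyl]chroman-2-ol | OC1[C@@H](CSc3ccccc3)[C@H](CC(C)C)c2c(OCOC)cc(OCOC)cc2O1 | intermediate
11 | 2-[(4S,5S)-7,7-dibromo-2-methyl-5-[(phenylsulfanyl)methyl]hept-6-en-4-yl]-3,5-bis(methoxymethoxy)phenol | BrC(Br)=C[C@@H](CSc1ccccc1)[C@H](CC(C)C)c1c(O)cc(OCOC)cc1OCOC | intermediate
12 | triisopropylsilyl ether of 11 | BrC(Br)=C[C@@H](CSc1ccccc1)[C@H](CC(C)C)c1c(O[Si](C(C)C)(C(C)C)C(C)C)cc(OCOC)cc1OCOC | intermediate
13 | terminal alkyne, (4S,5S)-hept-6-yn-4-yl analogue of 12 | C#C[C@@H](CSc1ccccc1)[C@H](CC(C)C)c1c(O[Si](C(C)C)(C(C)C)C(C)C)cc(OCOC)cc1OCOC | intermediate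
14 | (E)-alkenyl(dimethyl)alane from 13 (Al and CH3 cis) | C[Al](C)/C=C(\C)[C@@H](CSc1ccccc1)[C@H](CC(C)C)c1c(O[Si](C(C)C)(C(C)C)C(C)C)cc(OCOC)cc1OCOC | intermediate (not isolated)
15 | (2E,4S,5S)-5-[2,4-bis(methoxymethoxy)-6-(triisopropylsilyloxy)phenyl]-3,7-dimethyl-4-[(phenylsulfanyl)methyl]oct-2-en-1-ol | OC/C=C(\C)[C@@H](CSc1ccccc1)[C@H](CC(C)C)c1c(O[Si](C(C)C)(C(C)C)C(C)C)cc(OCOC)cc1OCOC | intermediate
16 | (2E,4S,5S)-phenylsulfonyl analogue of 15 | OC/C=C(\C)[C@@H](CS(=O)(=O)c1ccccc1)[C@H](CC(C)C)c1c(O[Si](C(C)C)(C(C)C)C(C)C)cc(OCOC)cc1OCOC | intermediate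
17 | (2R,3R)-epoxy alcohol of 16 | OC[C@H]1O[C@]1(C)[C@@H](CS(=O)(=O)c1ccccc1)[C@H](CC(C)C)c1c(O[Si](C(C)C)(C(C)C)C(C)C)cc(OCOC)cc1OCOC | intermediate
18 | free phenol of 17 | OC[C@H]1O[C@]1(C)[C@@H](CS(=O)(=O)c1ccccc1)[C@H](CC(C)C)c1c(O)cc(OCOC)cc1OCOC | intermediate (not isolated)
19 | (1R)-1-[(2S,3S,4S)-4-isobutyl-5,7-bis(methoxymethoxy)-2-methyl-3-[(phenylsulfonyl)methyl]chroman-2-yl]ethane-1,2-diol | OC[C@@H](O)[C@@]2(C)Oc3cc(OCOC)cc(OCOC)c3[C@@H](CC(C)C)[C@@H]2CS(=O)(=O)c1ccccc1 | intermediate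
20 | (2S,3S,4S)-4-isobutyl-5,7-bis(methoxymethoxy)-2-methyl-3-[(phenylsulfonyl)methyl]chroman-2-carbaldehyde | O=C[C@@]2(C)Oc3cc(OCOC)cc(OCOC)c3[C@@H](CC(C)C)[C@@H]2CS(=O)(=O)c1ccccc1 | intermediate
21 | (S)-(+)-carvone | CC1=CC[C@@H](CC1=O)C(C)=C | starting material
22 | (S)-5-(2-hydroxypropan-2-yl)-2-methylcyclohex-2-en-1-one | CC1=CC[C@@H](CC1=O)C(C)(C)O | intermediate
23 | (S)-2-methyl-5-[2-(triethylsilyloxy)propan-2-yl]cyclohex-2-en-1-one | CC1=CC[C@@H](CC1=O)C(C)(C)O[Si](CC)(CC)CC | intermediate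
24 | (5S)-6-hydroxy-2-methyl-5-[2-(triethylsilyloxy)propan-2-yl]cyclohex-2-en-1-one (C6 epimers) | CC1=CC[C@@H](C(O)C1=O)C(C)(C)O[Si](CC)(CC)CC | intermediate
25 | methyl (2Z,5R)-5-formyl-2,6-dimethyl-6-(triethylsilyloxy)hept-2-enoate | COC(=O)/C(C)=C\C[C@@H](C=O)C(C)(C)O[Si](CC)(CC)CC | intermediate
26 | methyl (2Z,5S)-5-(hydroxymethyl)-2,6-dimethyl-6-(triethylsilyloxy)hept-2-enoate | COC(=O)/C(C)=C\C[C@@H](CO)C(C)(C)O[Si](CC)(CC)CC | intermediate
27 | methyl (2Z,5R)-2,6-dimethyl-5-{[(1-phenyl-1H-tetrazol-5-yl)sulfanyl]methyl}-6-(triethylsilyloxy)hept-2-enoate | COC(=O)/C(C)=C\C[C@@H](CSc1nnnn1-c1ccccc1)C(C)(C)O[Si](CC)(CC)CC | intermediate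
28 | methyl (2Z,5R)-2,6-dimethyl-5-{[(1-phenyl-1H-tetrazol-5-yl)sulfonyl]methyl}-6-(triethylsilyloxy)hept-2-enoate | COC(=O)/C(C)=C\C[C@@H](CS(=O)(=O)c1nnnn1-c1ccccc1)C(C)(C)O[Si](CC)(CC)CC | intermediate
29 | Julia product: chroman of 20 linked by (E)-C9=C8 to the chain of 28 (stereocentres as in 20 and 28) | COC(=O)/C(C)=C\C[C@@H](/C=C/[C@@]2(C)Oc3cc(OCOC)cc(OCOC)c3[C@@H](CC(C)C)[C@@H]2CS(=O)(=O)c1ccccc1)C(C)(C)O[Si](CC)(CC)CC | intermediate
30 | C8–C9 saturated (Z)-enoate | COC(=O)/C(C)=C\C[C@@H](CC[C@@]2(C)Oc3cc(OCOC)cc(OCOC)c3[C@@H](CC(C)C)[C@@H]2CS(=O)(=O)c1ccccc1)C(C)(C)O[Si](CC)(CC)CC | intermediate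
31 | (Z)-allylic alcohol from 30 | OC/C(C)=C\C[C@@H](CC[C@@]2(C)Oc3cc(OCOC)cc(OCOC)c3[C@@H](CC(C)C)[C@@H]2CS(=O)(=O)c1ccccc1)C(C)(C)O[Si](CC)(CC)CC | intermediate
32 | (Z)-allylic mesylate of 31 | CS(=O)(=O)OC/C(C)=C\C[C@@H](CC[C@@]2(C)Oc3cc(OCOC)cc(OCOC)c3[C@@H](CC(C)C)[C@@H]2CS(=O)(=O)c1ccccc1)C(C)(C)O[Si](CC)(CC)CC | intermediate (not isolated)
33 | (Z)-allylic chloride | ClC/C(C)=C\C[C@@H](CC[C@@]2(C)Oc3cc(OCOC)cc(OCOC)c3[C@@H](CC(C)C)[C@@H]2CS(=O)(=O)c1ccccc1)C(C)(C)O[Si](CC)(CC)CC | intermediate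
34 | tricyclic sulfone: chroman trans-fused to the (Z)-cyclodecene, PhSO2 on C2 (epimers) | C/C1=C/C[C@H](C(C)(C)O[Si](CC)(CC)CC)CC[C@@]2(C)Oc3cc(OCOC)cc(OCOC)c3[C@@H](CC(C)C)[C@@H]2C(S(=O)(=O)c4ccccc4)C1 | intermediate
35 | desulfonylated tricycle (5,7-bis-MOM ether, triethylsilyl ether) | C/C1=C/C[C@H](C(C)(C)O[Si](CC)(CC)CC)CC[C@@]2(C)Oc3cc(OCOC)cc(OCOC)c3[C@@H](CC(C)C)[C@@H]2CC1 | intermediate
36 | 6,8-dibromo derivative of 35 | C/C1=C/C[C@H](C(C)(C)O[Si](CC)(CC)CC)CC[C@@]2(C)Oc3c(Br)c(OCOC)c(Br)c(OCOC)c3[C@@H](CC(C)C)[C@@H]2CC1 | intermediate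
37 | 6,8-diformyl derivative of 35 | C/C1=C/C[C@H](C(C)(C)O[Si](CC)(CC)CC)CC[C@@]2(C)Oc3c(C=O)c(OCOC)c(C=O)c(OCOC)c3[C@@H](CC(C)C)[C@@H]2CC1 | intermediate
38 | CNP0570248.1: 5,7-dihydroxy-4-isobutyl-2-methylchroman-6,8-dicarbaldehyde trans-fused at C2–C3 to a (Z)-methylcyclodecene bearing 2-hydroxypropan-2-yl (1S,7R,10R,7′S) | C/C1=C/C[C@H](C(C)(C)O)CC[C@@]2(C)Oc3c(C=O)c(O)c(C=O)c(O)c3[C@@H](CC(C)C)[C@@H]2CC1 | target

**Totals**
Total steps: 30. Longest linear sequence: 22 steps (steps 1, 3–14, 22–30).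

**Three steps most likely to fail**

Step 3 (organocatalytic Michael addition). The enantioselectivity with an aliphatic enal and the ortho-versus-para regioselectivity of phenol 5 are not guaranteed. The fallback sets out from 4 and comes back at 8. Phloroglucinol 4 is condensed with ethyl 5-methyl-3-oxohexanoate (CF3CO2H, rt, Pechmann condensation) to 5,7-dihydroxy-4-isobutylcoumarin F1. F1 is etherified (MOMCl, i-Pr2NEt) to 4-isobutyl-5,7-bis(methoxymethoxy)coumarin F2. Asymmetric conjugate reduction of F2 with CuH generated from Cu(OAc)2, DTBM-SEGPHOS and (EtO)2MeSiH (t-BuOH, toluene) gives lactone 8; the ligand enantiomer is fixed by a test run against 8. C7′ then comes from ligand-controlled hydride delivery, not from the C–C bond formation.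

Step 23 (selective reduction of C8=C9). The hindered disubstituted alkene may not be reduced cleanly beside the trisubstituted Z-enoate. The fallback sets out from 28 (with 20) and comes back at 30. Ozonolysis of 28 (O3, CH2Cl2/MeOH, −78 °C; Me2S) removes the enoate and gives (3R)-4-methyl-3-{[(1-phenyl-1H-tetrazol-5-yl)sulfonyl]methyl}-4-(triethylsilyloxy)pentanal F3. F3 is protected (HC(OMe)3, PPTS, MeOH) as its dimethyl acetal F4. Julia–Kocienski coupling of F4 with 20 gives the alkene acetal F5, whose only C=C bond is hydrogenated (H2, Rh/Al2O3, EtOAc) to the saturated acetal F6. PPTS in wet acetone frees the saturated aldehyde F7. Still–Gennari olefination of F7 with methyl 2-[bis(2,2,2-trifluoroethoxy)phosphoryl]propanoate (KN(SiMe3)2, 18-crown-6, THF, −78 °C) rebuilds the Z-enoate and gives 30.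

Step 26 (ten-membered ring closure by alkylation). Oligomerisation or elimination may win over cyclisation. The fallback sets out from 20 and 25 and comes back at 34; it makes C2–C3 intermolecularly and closes the ring at C8=C9 by metathesis. Wittig methylenation (Ph3P=CH2, THF) of 20 gives the 2-vinylchroman sulfone F8, and of 25 gives the diene ester F9. F9 is reduced (i-Bu2AlH) to the dienol F10 and converted (MsCl, collidine, LiCl) to the allylic chloride F11. The lithiated sulfone of F8 (n-BuLi, THF/DMPU, −78 °C) is alkylated with F11 to the triene sulfone F12. Ring-closing metathesis of the two vinyl groups (second-generation Grubbs catalyst RuCl2(=CHPh)(PCy3)(H2IMes), toluene, 80 °C, 0.001 M) gives the cyclodecadiene sulfone F13. Diimide reduction of the disubstituted ring alkene of F13 gives 34.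

**Further compounds**
F1 | step 3 | 5,7-dihydroxy-4-isobutylcoumarin | O=C1C=C(CC(C)C)c2c(O)cc(O)cc2O1
F2 | step 3 | 4-isobutyl-5,7-bis(methoxymethoxy)coumarin | O=C1C=C(CC(C)C)c2c(OCOC)cc(OCOC)cc2O1
F3 | step 23 | (3R)-4-methyl-3-{[(1-phenyl-1H-tetrazol-5-yl)sulfonyl]methyl}-4-(triethylsilyloxy)pentanal | O=CC[C@@H](CS(=O)(=O)c1nnnn1-c1ccccc1)C(C)(C)O[Si](CC)(CC)CC
F4 | step 23 | dimethyl acetal of F3 | COC(OC)C[C@@H](CS(=O)(=O)c1nnnn1-c1ccccc1)C(C)(C)O[Si](CC)(CC)CC
F5 | step 23 | alkene acetal (E-C8=C9, chroman as in 20) | COC(OC)C[C@@H](/C=C/[C@@]2(C)Oc3cc(OCOC)cc(OCOC)c3[C@@H](CC(C)C)[C@@H]2CS(=O)(=O)c1ccccc1)C(C)(C)O[Si](CC)(CC)CC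
F6 | step 23 | saturated acetal | COC(OC)C[C@@H](CC[C@@]2(C)Oc3cc(OCOC)cc(OCOC)c3[C@@H](CC(C)C)[C@@H]2CS(=O)(=O)c1ccccc1)C(C)(C)O[Si](CC)(CC)CC
F7 | step 23 | saturated aldehyde | O=CC[C@@H](CC[C@@]2(C)Oc3cc(OCOC)cc(OCOC)c3[C@@H](CC(C)C)[C@@H]2CS(=O)(=O)c1ccccc1)C(C)(C)O[Si](CC)(CC)CC
F8 | step 26 | 2-vinylchroman sulfone | C=C[C@@]2(C)Oc3cc(OCOC)cc(OCOC)c3[C@@H](CC(C)C)[C@@H]2CS(=O)(=O)c1ccccc1
F9 | step 26 | diene ester, methyl (2Z,5S)-2-methyl-5-[2-(triethylsilyloxy)propan-2-yl]hepta-2,6-dienoate | COC(=O)/C(C)=C\C[C@@H](C=C)C(C)(C)O[Si](CC)(CC)CC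
F10 | step 26 | dienol | OC/C(C)=C\C[C@@H](C=C)C(C)(C)O[Si](CC)(CC)CC
F11 | step 26 | allylic chloride | ClC/C(C)=C\C[C@@H](C=C)C(C)(C)O[Si](CC)(CC)CC
F12 | step 26 | triene sulfone (C2 epimers) | C=C[C@@]2(C)Oc3cc(OCOC)cc(OCOC)c3[C@@H](CC(C)C)[C@@H]2C(S(=O)(=O)c1ccccc1)C/C(C)=C\C[C@@H](C=C)C(C)(C)O[Si](CC)(CC)CC
F13 | step 26 | cyclodecadiene sulfone (C8=C9 in ring, C2 epimers) | C/C1=C/C[C@H](C(C)(C)O[Si](CC)(CC)CC)C=C[C@@]2(C)Oc3cc(OCOC)cc(OCOC)c3[C@@H](CC(C)C)[C@@H]2C(S(=O)(=O)c4ccccc4)C1
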